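**Retrosynthetic overview**
1. Target 19 ⇐ 18 by global O‑demethylation (last step).
2. 18 ⇐ 16: C7b–C10c bond; the seven‑membered ring is closed last by a new chiral‑acid‑catalysed 7‑endo hydroarylation of a 2‑hydroxystilbene, which sets C7b.
3. 16 ⇐ 10 + 14: Suzuki coupling of a C2‑symmetric aryl bromide with an (E)‑styryl boronate.
4. 10 ⇐ 6: both dihydrofuran rings are formed together by twofold Rh(II) donor/donor‑carbene C–H insertion (sets both C3), then C2 epimerisation to trans.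
5. 6 ⇐ 1 + 2 + 5: double Friedel–Crafts acylation, chelation‑controlled demethylation, O‑benzylation. Ring order: two dihydrofurans, then the cycloheptene.

Assumption 1: the absolute sense of induction of the two chiral catalysts (step 5 and step 10) is assigned by analogy; if either proves opposite, its enantiomer is used and nothing else changes.
Assumption 2: in the two‑directional steps the half‑reacted species is a transient of the same operation and is not numbered.
Locants: compounds 9–16 use benzo[1,2‑b:5,4‑b']difuran numbering (O1, C2, C3, C3a, C4, C4a, C5, C6, O7, C7a, C8, C8a). In 17–19, C7a/C8a are the O–CH and Ar–CH of the dihydrofuran outside the seven‑membered ring, C7c/C8c those of the other dihydrofuran, C8b the CH2 and C7b the CH(aryl) of the cycloheptene, and C10c the carbon of the dioxygenated benzo ring bonded to C7b.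

**Route**

Step 1
Reactants: 1 1‑bromo‑3,5‑dimethoxybenzene; 2 3,5‑dimethoxybenzoyl chloride (2.4 equiv)
Product: 3 (2‑bromo‑4,6‑dimethoxy‑1,3‑phenylene)bis[(3,5‑dimethoxyphenyl)methanone]
Conditions: AlCl3 (2.6 equiv), CH2Cl2, 0 °C → rt
Reagents that add atoms: none
Why: Twofold Friedel–Crafts acylation; the first aroyl group enters C2 (para to one OMe, ortho to the other) and the second enters the equivalent C6, which is meta to the new carbonyl and still the most activated site, while the acylating ring is deactivated by its own carbonyl.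

Step 2
Reactants: 3 (2‑bromo‑4,6‑dimethoxy‑1,3‑phenylene)bis[(3,5‑dimethoxyphenyl)methanone]
Product: 4 (2‑bromo‑4,6‑dihydroxy‑1,3‑phenylene)bis[(3,5‑dimethoxyphenyl)methanone]
Conditions: BCl3 (3 equiv), CH2Cl2, −78 → 0 °C; aqueous work‑up
Reagents that add atoms: none
Why: Chelation‑controlled Lewis acid demethylation removes only the two methyl ethers ortho to the ketones (six‑membered boron chelate) and leaves the four meta‑methoxy groups of the outer rings.

Step 3
Reactants: 4 (2‑bromo‑4,6‑dihydroxy‑1,3‑phenylene)bis[(3,5‑dimethoxyphenyl)methanone]; 5 4‑methoxybenzyl chloride (2.4 equiv)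
Product: 6 {2‑bromo‑4,6‑bis[(4‑methoxybenzyl)oxy]‑1,3‑phenylene}bis[(3,5‑dimethoxyphenyl)methanone]
Conditions: K2CO3, NaI (cat.), DMF, 60 °C
Reagents that add atoms: none
Why: Williamson ether synthesis on both phenols installs the 4‑methoxybenzyl groups whose CH2 carbons become C2 and C6 of the dihydrofurans.

Step 4
Reactants: 6 {2‑bromo‑4,6‑bis[(4‑methoxybenzyl)oxy]‑1,3‑phenylene}bis[(3,5‑dimethoxyphenyl)methanone]
Product: 7 bis‑hydrazone of 6 (both C=O replaced by C=N–NH2; C=N geometry immaterial)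
Conditions: N2H4 (anhydrous, 20 equiv), N2H4·HCl (cat.), DMSO, 90 °C
Reagents that add atoms: hydrazine (NN)
Why: Hydrazone condensation under forcing, mildly acidic conditions, needed because each carbonyl is flanked by Br and an ether, while the moderate temperature keeps substitution of the aryl bromide slow.

Step 5
Reactants: 7 bis‑hydrazone of 6
Product: 9 cis,cis‑bis(dihydrofuran) bromide (2S,3R,5R,6S)‑4‑bromo‑3,5‑bis(3,5‑dimethoxyphenyl)‑2,6‑bis(4‑methoxyphenyl)‑2,3,5,6‑tetrahydrobenzo[1,2‑b:5,4‑b']difuran, via bis‑diazo compound 8 (not isolated)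
Conditions: MnO2, CH2Cl2, 0 °C; filter; Rh2(R‑PTAD)4 (2 mol %), CH2Cl2, −20 °C → rt
Reagents that add atoms: none
Why: Hydrazone dehydrogenation followed by twofold enantioselective intramolecular donor/donor Rh‑carbene 1,5‑C–H insertion into the adjacent ArO–CH2–Ar bonds; the concerted insertion gives the cis dihydrofurans, the chiral Rh(II) carboxylate fixes both C3/C5 as R (C2/C6 are then S), and two independent catalyst‑controlled events enrich the C2‑symmetric product.

Step 6
Reactants: 9 cis,cis‑bis(dihydrofuran) bromide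
Product: 10 trans,trans‑bis(dihydrofuran) bromide (2R,3R,5R,6R)‑4‑bromo‑3,5‑bis(3,5‑dimethoxyphenyl)‑2,6‑bis(4‑methoxyphenyl)‑2,3,5,6‑tetrahydrobenzo[1,2‑b:5,4‑b']difuran
Conditions: TFA (5 equiv), CH2Cl2, 0 °C → rt
Reagents that add atoms: none
Why: Acid‑mediated epimerisation: reversible C2–O (C6–O) heterolysis to the 4‑methoxybenzyl cation and re‑closure gives the thermodynamically favoured trans rings, so C2/C6 become R while C3/C5 from step 5 are untouched.

Step 7
Reactants: 11 2‑hydroxy‑4‑methoxybenzaldehyde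
Product: 12 2‑[(tert‑butyldimethylsilyl)oxy]‑4‑methoxybenzaldehyde
Conditions: TBSCl, imidazole, DMF, rt
Reagents that add atoms: tert‑butyldimethylsilyl chloride (CC(C)(C)[Si](C)(C)Cl)
Why: Silyl protection of the phenol keeps the aldehyde electrophilic for the next step.

Step 8
Reactants: 12 2‑[(tert‑butyldimethylsilyl)oxy]‑4‑methoxybenzaldehyde; 13 bis[(pinacolato)boryl]methane (1.2 equiv)
Product: 14 tert‑butyl{5‑methoxy‑2‑[(E)‑2‑(4,4,5,5‑tetramethyl‑1,3,2‑dioxaborolan‑2‑yl)ethenyl]phenoxy}dimethylsilane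
Conditions: LiTMP (1.2 equiv), THF, −78 °C → rt
Reagents that add atoms: none
Why: Boron–Wittig olefination: the α‑boryl carbanion adds to the aldehyde and syn B–O elimination gives the (E)‑alkenyl boronate.

Step 9
Reactants: 10 trans,trans‑bis(dihydrofuran) bromide; 14 (E)‑styryl boronate (1.5 equiv)
Product: 16 2‑{(E)‑2‑[(2R,3R,5R,6R)‑3,5‑bis(3,5‑dimethoxyphenyl)‑2,6‑bis(4‑methoxyphenyl)‑2,3,5,6‑tetrahydrobenzo[1,2‑b:5,4‑b']difuran‑4‑yl]ethenyl}‑5‑methoxyphenol, via TBS‑protected stilbene 15 (not isolated)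
Conditions: SPhos Pd G3 (5 mol %), K3PO4, toluene/H2O (10:1), 90 °C; then TBAF, THF, rt
Reagents that add atoms: none
Why: Suzuki–Miyaura coupling (a dialkylbiarylphosphine ligand handles the di‑ortho‑substituted bromide) with retention of E geometry, then fluoride desilylation in the same flask frees the ortho‑phenol needed in step 10; no stereocentre is touched.

Step 10
Reactants: 16 C2‑symmetric 2‑hydroxystilbene
Product: 18 (7aR,8aR,7bR,7cR,8cR)‑hepta‑O‑methyl ether of 19 (only the 2‑OH of the C7b aryl ring free), via o‑quinone methide 17 (not isolated)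
Conditions: (R)‑3,3'‑bis(2,4,6‑triisopropylphenyl)‑BINOL N‑triflylphosphoramide (10 mol %), 5 Å MS, toluene (0.01 M), 40 °C
Reagents that add atoms: none
Why: Proposed new method: a chiral N‑triflylphosphoramide‑catalysed, catalyst‑controlled 7‑endo‑trig hydroarylation of a 2‑hydroxystilbene, in which the acid protonates C8b of the electron‑rich 2‑hydroxy‑4‑methoxystyryl unit, the resulting o‑quinone methide 17 stays hydrogen‑bonded to the chiral phosphoramidate, and C10c (ortho and para to OMe) of one of the two homotopic 3,5‑dimethoxyphenyl rings adds to C7b inside the chiral pocket, closing the seven‑membered ring with the aryl group syn to H‑8c (7bR), which is also the substrate‑preferred diastereomer because the C7b aryl then avoids the ortho‑OMe of the attacking ring (matched case); the closest known reaction types are chiral phosphoric acid‑catalysed additions of arenes to o‑quinone methides generated from o‑hydroxystyrenes and the achiral‑acid cyclisation of ε‑viniferin‑type stilbenes to ampelopsin B‑type cycloheptenes, neither shown as a catalyst‑controlled intramolecular seven‑ring closure.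

Step 11
Reactants: 18 hepta‑O‑methyl ether
Product: 19 target CNP0154047.1
Conditions: BBr3 (14 equiv), CH2Cl2, −78 → 0 °C; MeOH/H2O quench
Reagents that add atoms: none
Why: Lewis acid O‑demethylation of all seven aryl methyl ethers; the trans dihydrofurans and the C7b configuration are the thermodynamic arrangements, so reversible benzylic C–O ionisation under the acid does not change them.

**Compound list**
1 | 1‑bromo‑3,5‑dimethoxybenzene | COc1cc(Br)cc(OC)c1 | starting material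
2 | 3,5‑dimethoxybenzoyl chloride | COc1cc(cc(OC)c1)C(Cl)=O | starting material
3 | (2‑bromo‑4,6‑dimethoxy‑1,3‑phenylene)bis[(3,5‑dimethoxyphenyl)methanone] | COc1cc(OC)c(C(=O)c2cc(OC)cc(OC)c2)c(Br)c1C(=O)c1cc(OC)cc(OC)c1 | intermediate
4 | (2‑bromo‑4,6‑dihydroxy‑1,3‑phenylene)bis[(3,5‑dimethoxyphenyl)methanone] | Oc1cc(O)c(C(=O)c2cc(OC)cc(OC)c2)c(Br)c1C(=O)c1cc(OC)cc(OC)c1 | intermediate
5 | 4‑methoxybenzyl chloride | COc1ccc(CCl)cc1 | starting material
6 | {2‑bromo‑4,6‑bis[(4‑methoxybenzyl)oxy]‑1,3‑phenylene}bis[(3,5‑dimethoxyphenyl)methanone] | COc1ccc(COc2cc(OCc3ccc(OC)cc3)c(C(=O)c3cc(OC)cc(OC)c3)c(Br)c2C(=O)c2cc(OC)cc(OC)c2)cc1 | intermediate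
7 | bis‑hydrazone of 6 | COc1ccc(COc2cc(OCc3ccc(OC)cc3)c(C(=NN)c3cc(OC)cc(OC)c3)c(Br)c2C(=NN)c2cc(OC)cc(OC)c2)cc1 | intermediate
8 | bis‑diazo compound, 3‑bromo‑2,4‑bis[diazo(3,5‑dimethoxyphenyl)methyl]‑1,5‑bis[(4‑methoxybenzyl)oxy]benzene (not isolated) | COc1ccc(COc2cc(OCc3ccc(OC)cc3)c(C(=[N+]=[N-])c3cc(OC)cc(OC)c3)c(Br)c2C(=[N+]=[N-])c2cc(OC)cc(OC)c2)cc1 | intermediate
9 | (2S,3R,5R,6S)‑4‑bromo‑3,5‑bis(3,5‑dimethoxyphenyl)‑2,6‑bis(4‑methoxyphenyl)‑2,3,5,6‑tetrahydrobenzo[1,2‑b:5,4‑b']difuran (cis,cis) | COc1ccc([C@H]2Oc3cc4c(c(Br)c3[C@H]2c2cc(OC)cc(OC)c2)[C@@H](c2cc(OC)cc(OC)c2)[C@@H](c2ccc(OC)cc2)O4)cc1 | intermediate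
10 | (2R,3R,5R,6R)‑4‑bromo‑3,5‑bis(3,5‑dimethoxyphenyl)‑2,6‑bis(4‑methoxyphenyl)‑2,3,5,6‑tetrahydrobenzo[1,2‑b:5,4‑b']difuran (trans,trans) | COc1ccc([C@@H]2Oc3cc4c(c(Br)c3[C@H]2c2cc(OC)cc(OC)c2)[C@@H](c2cc(OC)cc(OC)c2)[C@H](c2ccc(OC)cc2)O4)cc1 | intermediate
11 | 2‑hydroxy‑4‑methoxybenzaldehyde | COc1ccc(C=O)c(O)c1 | starting material
12 | 2‑[(tert‑butyldimethylsilyl)oxy]‑4‑methoxybenzaldehyde | COc1ccc(C=O)c(O[Si](C)(C)C(C)(C)C)c1 | intermediate
13 | bis[(pinacolato)boryl]methane | CC1(C)OB(CB2OC(C)(C)C(C)(C)O2)OC1(C)C | starting material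
14 | tert‑butyl{5‑methoxy‑2‑[(E)‑2‑(4,4,5,5‑tetramethyl‑1,3,2‑dioxaborolan‑2‑yl)ethenyl]phenoxy}dimethylsilane | COc1ccc(/C=C/B2OC(C)(C)C(C)(C)O2)c(O[Si](C)(C)C(C)(C)C)c1 | intermediate
15 | TBS ether of 16 (not isolated) | COc1ccc([C@@H]2Oc3cc4c(c(/C=C/c5ccc(OC)cc5O[Si](C)(C)C(C)(C)C)c3[C@H]2c2cc(OC)cc(OC)c2)[C@@H](c2cc(OC)cc(OC)c2)[C@H](c2ccc(OC)cc2)O4)cc1 | intermediate
16 | 2‑{(E)‑2‑[(2R,3R,5R,6R)‑3,5‑bis(3,5‑dimethoxyphenyl)‑2,6‑bis(4‑methoxyphenyl)‑2,3,5,6‑tetrahydrobenzo[1,2‑b:5,4‑b']difuran‑4‑yl]ethenyl}‑5‑methoxyphenol | COc1ccc([C@@H]2Oc3cc4c(c(/C=C/c5ccc(OC)cc5O)c3[C@H]2c2cc(OC)cc(OC)c2)[C@@H](c2cc(OC)cc(OC)c2)[C@H](c2ccc(OC)cc2)O4)cc1 | intermediate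
17 | (E)‑o‑quinone methide from C8b protonation of 16: 6‑alkylidene‑3‑methoxycyclohexa‑2,4‑dienone, CH2 anti to C=O (not isolated) | COc1ccc([C@@H]2Oc3cc4c(c(C/C=C5\C=CC(OC)=CC5=O)c3[C@H]2c2cc(OC)cc(OC)c2)[C@@H](c2cc(OC)cc(OC)c2)[C@H](c2ccc(OC)cc2)O4)cc1 | intermediate
18 | (7aR,8aR,7bR,7cR,8cR)‑hepta‑O‑methyl ether of 19; C7b carries 2‑hydroxy‑4‑methoxyphenyl | COc1ccc([C@@H]2Oc3cc4c5c(c3[C@H]2c2cc(OC)cc(OC)c2)C[C@H](c2ccc(OC)cc2O)c2c(OC)cc(OC)cc2[C@H]5[C@H](c2ccc(OC)cc2)O4)cc1 | intermediate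
19 | CNP0154047.1, (7aR,8aR,7bR,7cR,8cR): central benzene fused to two trans‑2‑(4‑hydroxyphenyl)dihydrofurans (C8a bears 3,5‑dihydroxyphenyl) and to a cycloheptene made of C8b H2, C7b H(2,4‑dihydroxyphenyl), a 1,3‑dihydroxybenzo ring and C8c | Oc1ccc([C@@H]2Oc3cc4c5c(c3[C@H]2c2cc(O)cc(O)c2)C[C@H](c2ccc(O)cc2O)c2c(O)cc(O)cc2[C@H]5[C@H](c2ccc(O)cc2)O4)cc1 | target

**Totals**
Total steps: 11. Longest linear sequence: 9 steps (steps 1–6 and 9–11, from 1).

**Three steps most likely to fail**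

Step 4 (hydrazone formation at two di‑ortho‑substituted diaryl ketones). The fallback sets out from diketone 6. Thionation with Lawesson's reagent in toluene at 110 °C gives the bis‑thioketone F1, and the much more electrophilic C=S groups then condense with hydrazine hydrate in THF/EtOH at room temperature, with loss of hydrogen sulfide. This gives bis‑hydrazone 7, where the route is rejoined, and it avoids hot hydrazine next to the aryl bromide.

Step 5 (twofold asymmetric C–H insertion of a hindered carbene; selectivity is untested with two ortho substituents). The fallback sets out from diketone 6 and gives up catalyst control. A phosphazene base (P4‑t‑Bu, benzene, 80 °C) deprotonates the ArO–CH2–Ar groups, and intramolecular aldol‑type addition to the ketones with dehydration gives the bis‑benzofuran F2. Ionic hydrogenation (Et3SiH, TFA, CH2Cl2) then gives the trans,trans dihydrofurans as a statistical 1:1:2 mixture of 10, its enantiomer F3 and the meso isomer F4. The meso isomer is removed on silica and 10 is separated from F3 by preparative chiral SFC, so the route is rejoined at 10.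

Step 10 (the proposed new catalytic hydroarylation). The fallback sets out from stilbene 16 and uses known chemistry in the reverse order. BBr3 in CH2Cl2 (−78 → 0 °C) cleaves all seven methyl ethers to give the free octaphenol stilbene F5. Brief treatment with HCl in MeOH at room temperature then effects the substrate‑controlled, biomimetic cyclisation known for ε‑viniferin‑type stilbenes, in which the C7b cation is captured by the neighbouring resorcinol ring. This arrives directly at target 19; any material that already cyclises during the BBr3 step converges on the same product.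

**Further compounds**
F1 | step 4 | {2‑bromo‑4,6‑bis[(4‑methoxybenzyl)oxy]‑1,3‑phenylene}bis[(3,5‑dimethoxyphenyl)methanethione] | COc1ccc(COc2cc(OCc3ccc(OC)cc3)c(C(=S)c3cc(OC)cc(OC)c3)c(Br)c2C(=S)c2cc(OC)cc(OC)c2)cc1
F2 | step 5 | 4‑bromo‑3,5‑bis(3,5‑dimethoxyphenyl)‑2,6‑bis(4‑methoxyphenyl)benzo[1,2‑b:5,4‑b']difuran | COc1ccc(-c2oc3cc4oc(-c5ccc(OC)cc5)c(-c5cc(OC)cc(OC)c5)c4c(Br)c3c2-c2cc(OC)cc(OC)c2)cc1
F3 | step 5 | (2S,3S,5S,6S)‑enantiomer of 10 | COc1ccc([C@H]2Oc3cc4c(c(Br)c3[C@@H]2c2cc(OC)cc(OC)c2)[C@H](c2cc(OC)cc(OC)c2)[C@@H](c2ccc(OC)cc2)O4)cc1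
F4 | step 5 | meso (2R,3R,5S,6S)‑diastereomer of 10 | COc1ccc([C@@H]2Oc3cc4c(c(Br)c3[C@H]2c2cc(OC)cc(OC)c2)[C@H](c2cc(OC)cc(OC)c2)[C@@H](c2ccc(OC)cc2)O4)cc1
F5 | step 10 | 4‑{(E)‑2‑[(2R,3R,5R,6R)‑3,5‑bis(3,5‑dihydroxyphenyl)‑2,6‑bis(4‑hydroxyphenyl)‑2,3,5,6‑tetrahydrobenzo[1,2‑b:5,4‑b']difuran‑4‑yl]ethenyl}benzene‑1,3‑diol | Oc1ccc([C@@H]2Oc3cc4c(c(/C=C/c5ccc(O)cc5O)c3[C@H]2c2cc(O)cc(O)c2)[C@@H](c2cc(O)cc(O)c2)[C@H](c2ccc(O)cc2)O4)cc1
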